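Take the logarithm of every rate factor and count in decades, one decade being a factor of ten, so that factors add.

| flask | J | D | Z | remark |
|---|---|---|---|---|
| cedar | 0.15 M | 0.95 equiv | 1.5 mol% | run made earlier |
| alder | 0.22 M | 0.95 equiv | 1.5 mol% | run made earlier |
| elm | 0.30 M | 0.95 equiv | 3 mol% | run made earlier |
| flask | 0.30 M | 0.950 equiv | 1.5 mol% |  |

| cedar: time / h | cedar: X / % | alder: time / h | alder: X / % | elm: time / h | elm: X / % |
|---|---|---|---|---|---|
| 0.667 | 0.6 | 0.200 | 0.4 | 0.667 | 12.9 |
| 1.33 | 3.1 | 0.417 | 1.1 | 1.33 | 26.2 |
| 2.00 | 5.0 | 1.00 | 3.8 | 2.00 | 34.6 |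
| 2.50 | 3.5 | 2.50 | 12.5 | 2.50 | 41.2 |

(readings scatter by 1 percentage point)

- what has left J counts as converted, also if it is not yet product

- factor on the rate of making X when 20% of the J are converted if D is charged twice over
- factor on the rate when 20% of the J are converted if Z is charged at 8 mol% instead

Read the speed first. The elm run starts at 0.193 h⁻¹ of its J, and the alder run, between its last two readings, goes at 0.0580 h⁻¹, a reading 0.522 decades lower. First order in D and in Z predicts 0.570 decades, so take both orders as one. The flask is the elm run with half the Z, which by my reckoning gives a start of 0.0967 h⁻¹, a time constant of 10.3 h.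

Now count what slows it. In my count for the flask, going from 20% to 85.0% conversion, J loses 0.727 decades and D, taken as used one for one with J, loses 0.875. Their sum, 1.60 decades, is the slowing, the drop in rate between those two conversions at first order in each, so my count stretches the flask's time constant by a factor 39.8 at 85.0% against 20% conversion.

The same count gives my answers: 2.27 for D and 5.33 for Z. The forecast says 1.9 and 7, lower on D and higher on Z, with “so D order is probably 1 but could be lower”.

The flask gives 1.80 for D and 5.86 for Z.

J + Z ⇌ Z + L (K = 0.570, k = 3.07 M⁻¹ min⁻¹); D + Z + L → Z + X (k = 8.25 M⁻² min⁻¹); Z ⇌ G (K = 0.720, k = 0.00582 min⁻¹) By 0.400 h the step from J to L had brought J to 78.7% and L to 18.7%, while X stood at 2.60% and D at 97.3%, more than the 78.9% my count assumed. L and D then made X while Z passed into G, with Z at 59.6% and G at 40.4% of the catalyst charged at 4.00 h. Between 20% and 85.0% conversion the flask's rate fell to 0.058 of its value, which is 1.24 decades against a slowing of 1.60.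

(All runs stem from a simulated flask with made-up constants; scatter was added.)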